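**Retrosynthetic overview**

1. Target 12 ⇒ saturated trans lactone diacid 10: the exocyclic C=CH2 is put on last by α-carboxylation and decarboxylative methylenation (carbon from formaldehyde).
2. γ-Lactone 10 ⇒ trans-2-alkyl-3-carboxycyclobutanone 8: Baeyer–Villiger ring expansion (1,2-shift of the chain-bearing carbon from carbon to oxygen, with retention), run in one pot with oxidative cleavage of the terminal alkene to the chain-end CO2H.
3. Cyclobutanone C2–chain bond ⇒ 3-oxocyclobutane-1-carboxylic acid 7 + hexadeca-1,15-diene 6: a new catalytic desymmetrising anti-Markovnikov hydroalkylation that sets both stereocentres.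
4. Diene 6 ⇒ 5-bromopent-1-ene (used in two successive steps) + 1-bromo-6-chlorohexane: two copper-catalysed alkyl–alkyl couplings, first at the C–Br end, then through the Grignard reagent of the chloride end.
5. Ring order: the four-membered carbocycle is bought; the only ring made is the five-membered lactone, by expansion of that ring.

Assumption: the absolute sense of induction of the new desymmetrisation (and of the chiral lithium amide in its fallback) cannot be predicted with certainty; in each case the enantiomer is chosen to give the (1S,2R) series.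

**Route**

Step 1
Reactants: 1 5-bromopent-1-ene; 2 1-bromo-6-chlorohexane
Product: 4 undec-10-en-1-yl chloride (11-chloroundec-1-ene), via pent-4-en-1-ylmagnesium bromide 3 (not isolated)
Conditions: 1 (1.15 equiv), Mg, THF, 40 °C; then added to 2 (1.0 equiv), Li2CuCl4 (2 mol %), THF, −10 to 0 °C
Reagents that add atoms: none
Why: Kochi-type copper-catalysed sp3–sp3 cross-coupling of a primary alkyl Grignard reagent, chemoselective for the C–Br bond of 2 while the C–Cl bond stays intact; no stereocentre is formed.

Step 2
Reactants: 4 undec-10-en-1-yl chloride; 1 5-bromopent-1-ene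
Product: 6 hexadeca-1,15-diene, via undec-10-en-1-ylmagnesium chloride 5 (not isolated)
Conditions: 4, Mg (I2 cat.), THF, reflux; then 1 (1.1 equiv), Li2CuCl4 (3 mol %), THF/NMP, 0 °C to rt
Reagents that add atoms: none
Why: the primary alkyl chloride forms its Grignard reagent in refluxing THF, and a second Kochi-type copper-catalysed coupling with primary bromide 1 completes the C16 chain (5 + 6 + 5 carbons); no stereocentre is formed.

Step 3
Reactants: 7 3-oxocyclobutane-1-carboxylic acid; 6 hexadeca-1,15-diene
Product: 8 (1S,2R)-2-(hexadec-15-en-1-yl)-3-oxocyclobutane-1-carboxylic acid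
Conditions: 6 (4 equiv), [Ir(Fmppy)2(dtbbpy)]PF6 (1 mol %), N1,N1-diethyl-3,3-dimethylbutane-1,2-diamine·TfOH (20 mol %; enantiomer chosen for the 1S,2R product), 2,4,6-iPr3C6H2SH (20 mol %), MeCN/DME, blue LEDs (450 nm), 0 °C; acid–base extraction returns excess 6
Reagents that add atoms: none
Why: Proposed new method: the chiral primary amine condenses with 7 to give equilibrating enamines toward either enantiotopic α-CH2, the excited trivalent iridium photocatalyst oxidises the enamine to an enaminyl radical cation that adds through its α-carbon to a terminal CH2 of 6 (anti-Markovnikov), the secondary alkyl radical is quenched by hydrogen-atom transfer from the thiol and the thiyl radical is reduced by the formally divalent iridium complex, so the process is redox-neutral; the tert-butyl group of the catalyst shields one enamine face, so only the enamine whose open face is also anti to the ring CO2H reacts fast (Curtin–Hammett), which selects one enantiotopic α-carbon (fixing C1 as S) and gives the trans C2 centre (R), reinforced by enamine-mediated epimerisation to the more stable trans isomer; the closest known reactions are the photoredox/enamine/thiol triple-catalytic α-alkylation of aldehydes with simple olefins, the SOMO α-allylation of cyclic ketones and the amine-catalysed desymmetrising aldol and Michael reactions of 3-substituted cyclobutanones.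

Step 4
Reactants: 8 (1S,2R)-2-(hexadec-15-en-1-yl)-3-oxocyclobutane-1-carboxylic acid
Product: 10 (2R,3S)-2-(14-carboxytetradecyl)-5-oxooxolane-3-carboxylic acid, via ozonide 9 (not isolated)
Conditions: O3, CH2Cl2, −78 °C; N2 purge, evaporate; then HCO2H, 30% H2O2, 0 to 50 °C
Reagents that add atoms: ozone [O-][O+]=O; hydrogen peroxide OO
Why: Criegee ozonolysis of the terminal alkene gives ozonide 9, and performic acid formed in the flask then cleaves it oxidatively to the chain CO2H and effects the Baeyer–Villiger ring expansion of the cyclobutanone, in which the more substituted chain-bearing carbon migrates from carbon to oxygen with retention, so both stereocentres are carried over unchanged into the trans lactone.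

Step 5
Reactants: 10 (2R,3S)-2-(14-carboxytetradecyl)-5-oxooxolane-3-carboxylic acid
Product: 12 (2R,3S)-2-(14-carboxytetradecyl)-4-methylidene-5-oxooxolane-3-carboxylic acid, via α-carboxy lactone triacid 11 (not isolated)
Conditions: MeOMgOCO2Me (2 M in DMF, 40 equiv), 135 °C, 60 h; aq. HCl, 0 °C; then 37% aq. HCHO, PhNHMe, NaOAc, AcOH, rt
Reagents that add atoms: formaldehyde C=O
Why: Stiles carboxylation of the lactone α-CH2 (magnesium chelate; this CO2 unit comes from MeOMgOCO2Me and is lost again) followed by decarboxylative Mannich-type methylenation with formaldehyde and the secondary amine, a sequence proven on trans paraconic acids; the two stereocentres are not touched and trans is the thermodynamic arrangement.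

**Compound list**

1 | 5-bromopent-1-ene | C=CCCCBr | starting material
2 | 1-bromo-6-chlorohexane | ClCCCCCCBr | starting material
3 | pent-4-en-1-ylmagnesium bromide | C=CCCC[Mg]Br | intermediate
4 | undec-10-en-1-yl chloride (11-chloroundec-1-ene) | C=CCCCCCCCCCCl | intermediate
5 | undec-10-en-1-ylmagnesium chloride | C=CCCCCCCCCC[Mg]Cl | intermediate
6 | hexadeca-1,15-diene | C=CCCCCCCCCCCCCC=C | intermediate
7 | 3-oxocyclobutane-1-carboxylic acid | O=C1CC(C1)C(=O)O | starting material
8 | (1S,2R)-2-(hexadec-15-en-1-yl)-3-oxocyclobutane-1-carboxylic acid (trans) | C1C(=O)[C@H](CCCCCCCCCCCCCCC=C)[C@H]1C(=O)O | intermediate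
9 | (1S,2R)-3-oxo-2-[14-(1,2,4-trioxolan-3-yl)tetradecyl]cyclobutane-1-carboxylic acid (trioxolane carbon unassigned) | C1C(=O)[C@H](CCCCCCCCCCCCCCC2OCOO2)[C@H]1C(=O)O | intermediate
10 | (2R,3S)-2-(14-carboxytetradecyl)-5-oxooxolane-3-carboxylic acid (trans) | C1C(=O)O[C@H](CCCCCCCCCCCCCCC(=O)O)[C@H]1C(=O)O | intermediate
11 | (2R,3S)-2-(14-carboxytetradecyl)-5-oxooxolane-3,4-dicarboxylic acid (C4 unassigned) | OC(=O)C1C(=O)O[C@H](CCCCCCCCCCCCCCC(=O)O)[C@H]1C(=O)O | intermediate
12 | (2R,3S)-2-(14-carboxytetradecyl)-4-methylidene-5-oxooxolane-3-carboxylic acid | C=C1C(=O)O[C@H](CCCCCCCCCCCCCCC(=O)O)[C@H]1C(=O)O | target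

**Step count and risks**

Total step count: 5. Longest linear sequence: 5 steps (1 → 4 → 6 → 8 → 10 → 12).

The three steps most likely to fail:

Step 3 (the proposed new step). Risks are slow intermolecular addition of the enaminyl radical cation to an unactivated 1-alkene, a second alkylation at the other α-carbon, oxidation of the free carboxylate, and modest enantioselectivity. The free acid is run without base and with a photocatalyst whose excited state (about +0.8 V) oxidises the enamine but not the acid. The fallback uses known chemistry, sets out from 7 and 6 and comes back at 8. Acid 7 is esterified with isobutene and catalytic H2SO4 to tert-butyl 3-oxocyclobutane-1-carboxylate F1. Enantioselective deprotonation of F1 with C2-symmetric LiN(CHMePh)2 of the appropriate handedness and in situ Me3SiCl (THF, −100 °C), a desymmetrisation established for 3-substituted cyclobutanones, gives tert-butyl (1S)-3-(trimethylsilyloxy)cyclobut-2-ene-1-carboxylate F2. MeLi converts F2 to lithium (3S)-3-(tert-butoxycarbonyl)cyclobut-1-en-1-olate F3. Separately, radical anti-Markovnikov addition of one equivalent of HBr (dibenzoyl peroxide, hexane) to excess 6 gives 16-bromohexadec-1-ene F4. Alkylation of F3 with F4 (THF/DMPU, −78 to 0 °C) takes place anti to the ester and gives tert-butyl (1S,2R)-2-(hexadec-15-en-1-yl)-3-oxocyclobutane-1-carboxylate F5. CF3CO2H in CH2Cl2 then returns 8.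

Step 4. Risks are the regiochemistry of the ring expansion and the handling of a peroxidic mixture in which the ozonide is partly replaced by acyloxy hydroperoxides (these converge on the same acid). The fallback sets out from 8 and comes back at 10, and separates and reorders the two oxidations with other oxidants. Nucleophilic Baeyer–Villiger oxidation with 30% H2O2 in AcOH (0 °C to rt), which leaves the unactivated alkene alone, gives (2R,3S)-2-(hexadec-15-en-1-yl)-5-oxooxolane-3-carboxylic acid F6, which can be purified and its regiochemistry checked. The terminal alkene of F6 is then cleaved to the acid with RuCl3 (2 mol %) and NaIO4 in MeCN/EtOAc/H2O to give 10.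

Step 5. Risks are incomplete carboxylation in the presence of two carboxylates at 135 °C and isomerisation of the exocyclic alkene into the ring. The fallback sets out from 10 and comes back at 12, and replaces carboxylation/decarboxylation by direct enolate aminomethylation and Hofmann-type elimination. LiN(iPr)2 (3.3 equiv, THF, −78 °C) gives the trilithium lactone-enolate dicarboxylate of 10 F7. Me2N=CH2 I (Eschenmoser's salt) converts F7 to (2R,3S)-2-(14-carboxytetradecyl)-4-[(dimethylamino)methyl]-5-oxooxolane-3-carboxylic acid F8. MeI in MeOH gives the trimethylammonium iodide of F8 F9, and aqueous NaHCO3 at rt eliminates it to 12.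

**Further compounds**

F1 | step 3 | tert-butyl 3-oxocyclobutane-1-carboxylate | O=C1CC(C1)C(=O)OC(C)(C)C
F2 | step 3 | tert-butyl (1S)-3-(trimethylsilyloxy)cyclobut-2-ene-1-carboxylate | C1C(O[Si](C)(C)C)=C[C@H]1C(=O)OC(C)(C)C
F3 | step 3 | lithium (3S)-3-(tert-butoxycarbonyl)cyclobut-1-en-1-olate | C1C(O[Li])=C[C@H]1C(=O)OC(C)(C)C
F4 | step 3 | 16-bromohexadec-1-ene | C=CCCCCCCCCCCCCCCBr
F5 | step 3 | tert-butyl (1S,2R)-2-(hexadec-15-en-1-yl)-3-oxocyclobutane-1-carboxylate | C1C(=O)[C@H](CCCCCCCCCCCCCCC=C)[C@H]1C(=O)OC(C)(C)C
F6 | step 4 | (2R,3S)-2-(hexadec-15-en-1-yl)-5-oxooxolane-3-carboxylic acid | C1C(=O)O[C@H](CCCCCCCCCCCCCCC=C)[C@H]1C(=O)O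
F7 | step 5 | trilithium lactone-enolate dicarboxylate of 10 | [Li+].[Li+].[Li+].C1=C([O-])O[C@H](CCCCCCCCCCCCCCC(=O)[O-])[C@H]1C(=O)[O-]
F8 | step 5 | (2R,3S)-2-(14-carboxytetradecyl)-4-[(dimethylamino)methyl]-5-oxooxolane-3-carboxylic acid (C4 unassigned) | CN(C)CC1C(=O)O[C@H](CCCCCCCCCCCCCCC(=O)O)[C@H]1C(=O)O
F9 | step 5 | trimethylammonium iodide of F8 | C[N+](C)(C)CC1C(=O)O[C@H](CCCCCCCCCCCCCCC(=O)O)[C@H]1C(=O)O.[I-]
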